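**Retrosynthetic overview**
1. The target is a cis-fused decalin (C5–C10 fusion, angular C10 methyl, C8 exocyclic methylene, C4 carboxyl). It is traced back to cis-octalone 28 (C8 ketone, C9 alkylidene, C3=C4 enoate) through O15 caffeoylation (malonate half ester, Knoevenagel–Doebner), C4 methylation, C8 methylenation and hydrogenation.
2. Key disconnection: ring B (C5–C10) arises by anionic oxy-Cope shift of the 2-vinylbicyclo[2.2.2]oct-5-en-2-ol 25 (C5–C6 formed, C3–C8 broken). The strategy rests on this mapping: bridgehead C10 (methyl), carbinol C8 and ester-bearing alkene carbon C4 of the bicycle become the cis ring fusion, the C8 carbonyl and the C4 ester of the decalin.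
3. 25 comes from vinyl addition to enone 23, made by aldol condensation of bicyclic ketone 15 (C9 is its only enolisable carbon) with aldehyde 19, which brings C13 from methyl (R)-3-methylglutarate.
4. 15 comes from the Diels–Alder reaction of a masked o-benzoquinone (from phenol 5) with tert-butyl acrylate as a traceless two-carbon unit: the ketal is removed with SmI2, the carboxyl serves for resolution and is then removed by Barton decarboxylation.
5. Ring order: the bicyclo[2.2.2]octene that holds ring A (C1–C5, C10) first (step 4), ring B second (step 13).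

Key step: step 13

Remarks on the chemistry (before the steps):
- Skeletal atoms carry labdane numbers (C1–C20) in all intermediates; names of bicyclic compounds use bicyclo[2.2.2]octene locants.
- Compounds 8–10 are racemic; their SMILES show the enantiomer that is carried on.
- Assumption: the Diels–Alder adduct 8 has the acrylate ester on C2 and endo (syn to C4=C5); neither point matters after step 8.
- The enantiomer of 1-phenylethylamine that furnishes the less soluble salt with the required enantiomer of 10 is the one used.

Step 1
Reactants: 1 methyl 4-hydroxy-3-methylbenzoate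
Product: 2 methyl 3-bromo-4-hydroxy-5-methylbenzoate
Conditions: Br2, AcOH, rt
Reagents that add atoms: bromine BrBr
Why: Electrophilic aromatic bromination: the hydroxyl directs to its only free ortho position, since the para position carries the ester and the other ortho position the methyl group.

Step 2
Reactants: 2 methyl 3-bromo-4-hydroxy-5-methylbenzoate
Product: 3 methyl 3-bromo-4-methoxy-5-methylbenzoate
Conditions: MeI, K2CO3, DMF, 40 °C
Reagents that add atoms: iodomethane CI
Why: Williamson ether synthesis: the phenoxide formed with K2CO3 is methylated on oxygen by SN2 attack on MeI, the two ortho substituents slowing but not preventing the reaction.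

Step 3
Reactants: 3 methyl 3-bromo-4-methoxy-5-methylbenzoate
Product: 5 methyl 3-hydroxy-4-methoxy-5-methylbenzoate, via aryl pinacolboronate 4 (not isolated)
Conditions: Pd(dppf)Cl2 (cat.), B2pin2, KOAc, dioxane, 90 °C; then KHSO5 (as 2KHSO5·KHSO4·K2SO4), acetone/H2O, 0 °C
Reagents that add atoms: bis(pinacolato)diboron CC1(C)OB(OC1(C)C)B1OC(C)(C)C(C)(C)O1 (boryl group of 4 only); potassium peroxymonosulfate [K+].[O-]S(=O)(=O)OO (phenol oxygen)
Why: Miyaura borylation of the aryl bromide followed by oxidative ipso-hydroxylation of the boronate (aryl shift from boron to oxygen) replaces bromine by hydroxyl under conditions that leave the methyl ester intact.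

Step 4
Reactants: 5 methyl 3-hydroxy-4-methoxy-5-methylbenzoate; 6 tert-butyl acrylate
Product: 8 rac-7-tert-butyl 2-methyl 5,5-dimethoxy-4-methyl-6-oxobicyclo[2.2.2]oct-2-ene-2,7-dicarboxylate (7-ester syn to C2=C3), via masked o-benzoquinone 7 (not isolated)
Conditions: PhI(OAc)2 (1.2 equiv), 6 (10 equiv), MeOH, slow addition of 5, rt → 50 °C
Reagents that add atoms: methanol CO
Why: Oxidative dearomatisation of the 2-methoxyphenol by PhI(OAc)2 in methanol gives the o-quinone monoketal 7, whose diene C3=C4–C5=C10 adds the acrylate in a Diels–Alder reaction (the C10 methyl slows self-dimerisation); the cycloaddition fixes the bridgeheads C3 and C10 relative to each other, and the product is racemic.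

Step 5
Reactants: 8 rac-dimethoxy keto diester
Product: 9 rac-7-tert-butyl 2-methyl 4-methyl-6-oxobicyclo[2.2.2]oct-2-ene-2,7-dicarboxylate
Conditions: SmI2 (5 equiv), THF/MeOH, −78 → 0 °C
Reagents that add atoms: none
Why: Samarium diiodide reduction of an α-alkoxy ketone: electron transfer to the C8 carbonyl expels methoxide from C9 and the samarium enolate is protonated by methanol, twice, leaving C9 as CH2, while the esters and the ketone itself are not reduced at low temperature without a polar additive.

Step 6
Reactants: 9 rac-keto diester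
Product: 10 rac-2-(methoxycarbonyl)-4-methyl-6-oxobicyclo[2.2.2]oct-2-ene-7-carboxylic acid (locants as in 9)
Conditions: CF3CO2H, CH2Cl2, 0 °C → rt
Reagents that add atoms: none
Why: Acidolysis of the tert-butyl ester (loss of 2-methylpropene through the tert-butyl cation) frees the C2 carboxyl selectively, the methyl enoate and the ketone being stable to trifluoroacetic acid.

Step 7
Reactants: 10 rac-keto acid
Product: 11 1-phenylethylammonium salt of the (1R,4R)-enantiomer of 10
Conditions: 1-phenylethylamine (0.5 equiv; the enantiomer that crystallises with the (1R,4R)-acid), EtOAc/iPrOH, crystallisation, two recrystallisations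
Reagents that add atoms: 1-phenylethylamine CC(N)c1ccccc1
Why: Classical resolution by diastereomeric salt formation: with half an equivalent of the enantiopure amine the less soluble salt crystallises and the other enantiomer of 10 stays in solution as free acid; the salt is recrystallised to constant rotation and its absolute configuration is checked by X-ray analysis, which fixes C3 and C10 as one enantiomer.

Step 8
Reactants: 11 ammonium salt
Product: 15 methyl (1R,4R)-4-methyl-6-oxobicyclo[2.2.2]oct-2-ene-2-carboxylate, via free acid 12 (not isolated), via acid chloride 13 (not isolated), via thiohydroxamate ester 14 (not isolated)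
Conditions: 1 M HCl/EtOAc (extraction); (COCl)2, DMF (cat.), CH2Cl2, 0 °C → rt; then sodium salt of 1-hydroxypyridine-2(1H)-thione, DMAP (cat.), t-BuSH (20 equiv), toluene, tungsten lamp, rt → 80 °C
Reagents that add atoms: oxalyl chloride O=C(Cl)C(=O)Cl (chlorine of 13 only); sodium salt of 1-hydroxypyridine-2(1H)-thione [Na+].[O-]N1C=CC=CC1=S (thiohydroxamate of 14 only)
Why: Barton reductive decarboxylation: the O-acyl thiohydroxamate 14 fragments in a thiyl-radical chain to CO2 and the C2 radical, which takes hydrogen from the thiol (kept in large excess so that hydrogen transfer outruns homoallyl and acyl-shift rearrangements of the radical); C2 becomes CH2, so its configuration and the regiochemistry of step 4 are erased and the bridgeheads are untouched.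

Step 9
Reactants: 16 methyl (R)-3-methylglutarate
Product: 18 methyl (3R)-5-[tert-butyl(dimethyl)silyl]oxy-3-methylpentanoate, via hydroxy ester 17 (not isolated)
Conditions: BH3·SMe2, THF, 0 °C → rt; MeOH quench, concentration; then TBSCl, imidazole, DMF, rt
Reagents that add atoms: tert-butyldimethylsilyl chloride CC(C)(C)[Si](C)(C)Cl
Why: Borane reduces the carboxylic acid (through its acyloxyborane) much faster than the ester, and immediate silylation of the primary hydroxyl prevents lactonisation of 17; the stereocentre is not involved and becomes C13 of the target.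

Step 10
Reactants: 18 silyloxy ester
Product: 19 (3R)-5-[tert-butyl(dimethyl)silyl]oxy-3-methylpentanal
Conditions: iBu2AlH (1.05 equiv), CH2Cl2, −78 °C; aq Rochelle salt
Reagents that add atoms: none
Why: Partial reduction of the ester with iBu2AlH at −78 °C stops at the tetrahedral aluminium hemiacetal, which gives the aldehyde on work-up; the stereocentre is β to the carbonyl and cannot epimerise.

Step 11
Reactants: 15 bicyclic ketone; 19 aldehyde
Product: 23 methyl (1R,4S,5Z)-5-[(3S)-5-[tert-butyl(dimethyl)silyl]oxy-3-methylpentylidene]-4-methyl-6-oxobicyclo[2.2.2]oct-2-ene-2-carboxylate, via lithium enolate 20 (not isolated), via aldol adduct 21 (not isolated), via mesylate 22 (not isolated)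
Conditions: LiN(SiMe3)2, THF, −78 °C; 19, −78 °C; aq NH4Cl; then MsCl, Et3N, CH2Cl2, 0 °C; DBU, rt
Reagents that add atoms: lithium bis(trimethylsilyl)amide [Li+].C[Si](C)(C)[N-][Si](C)(C)C (lithium of 20 only); methanesulfonyl chloride CS(=O)(=O)Cl (mesyl group of 22 only)
Why: Directed aldol condensation: the ketone can enolise only towards C9 (its other α-carbon, C3, is a bridgehead), the lithium enolate adds to the aldehyde and mesylation/E1cB elimination gives the exocyclic enone, expected with the chain turned away from the in-plane C10 methyl (Z); the alkene geometry is of no consequence because C9=C11 is hydrogenated in step 14.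

Step 12
Reactants: 23 enone; 24 vinylmagnesium bromide
Product: 25 methyl (1R,4S,5Z,6R)-6-ethenyl-6-hydroxy-4-methyl-5-[(3S)-5-[tert-butyl(dimethyl)silyl]oxy-3-methylpentylidene]bicyclo[2.2.2]oct-2-ene-2-carboxylate (vinyl syn to the C4=C5 bridge)
Conditions: CeCl3 (anhydrous, 2 equiv), 24 (2 equiv), THF, −78 °C; aq NH4Cl
Reagents that add atoms: none
Why: 1,2-Addition of the vinylcerium reagent, which suppresses conjugate addition, enolisation and attack on the ester; the reagent should approach C8 from the side of the C4=C5 etheno bridge, less hindered than the side of the C1–C2 ethano bridge with its inward C–H bonds, so that the new C8 stereocentre carries the vinyl group syn to C4=C5 and the hydroxyl syn to C1–C2.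

Step 13
Reactants: 25 vinyl carbinol
Product: 28 methyl (4aS,8aS,5Z)-5-[(3S)-5-[tert-butyl(dimethyl)silyl]oxy-3-methylpentylidene]-4a-methyl-6-oxo-3,4,4a,5,6,7,8,8a-octahydronaphthalene-1-carboxylate (cis-fused), via potassium alkoxide 26 (not isolated), via potassium enolate 27 (not isolated)
Conditions: KH (2 equiv), 18-crown-6 (2 equiv), THF, 0 °C → rt, monitored; AcOH/THF, −78 °C
Reagents that add atoms: potassium hydride [K+].[H-] (potassium of 26 and 27 only)
Why: Deprotonation gives alkoxide 26, whose C8–O⁻ weakens the adjacent C3–C8 bond so that the 1,5-diene C6=C7–C8–C3–C4=C5 undergoes a [3,3] sigmatropic shift (anionic oxy-Cope rearrangement, the known behaviour of 2-vinylbicyclo[2.2.2]oct-5-en-2-oxides) through the boat-like array that the bicycle imposes, forming C5–C6, breaking C3–C8 and giving the cross-conjugated enolate 27 (C7=C8) and the C3=C4 enoate. Ring B (C5–C6–C7–C8–C9–C10) is closed as a six-membered carbocycle by this sigmatropic bond formation, while ring A (C10–C1–C2–C3–C4–C5) is released intact from two of the bridges. The one new stereocentre, C5, is set by suprafacial delivery of C6 to the face of C4=C5 that looks at the vinyl group; since C5 and the methyl-bearing bridgehead C10 are neighbours held in the bicycle, H-5 and the C10 methyl must come out cis, and the configuration fixed at C10 by the resolution is relayed to C5. The step needs the [3,3] shift to win over fragmentation of the alkoxide and over acylation of enolate carbon C7 by the C4 ester; the vinyl group placed syn to the etheno bridge in step 12, the acceptor ester on C4 that lowers the barrier, and a cold acetic acid quench as soon as 25 is consumed are meant to secure this. The second 1,5-diene (C11=C9–C8–C3–C4=C5) cannot react, because a C11–C5 bond would close a four-membered ring.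

Step 14
Reactants: 28 cis-fused octalone
Product: 29 methyl 5-[(3S)-5-[tert-butyl(dimethyl)silyl]oxy-3-methylpentyl]-4a-methyl-6-oxodecahydronaphthalene-1-carboxylate (4a-methyl, H-8a and H-5 on one face, side chain on the other; ester-bearing C4 as a mixture)
Conditions: H2 (1–3 atm), Pd on carbon (10 wt %), EtOAc, rt; crude product taken on without exposure to base
Reagents that add atoms: none
Why: Heterogeneous hydrogenation of the two conjugated trisubstituted alkenes: hydrogen should add to C9=C11 from the convex face of the cis-fused bicycle (the face of H-5 and the C10 methyl, ring A being folded under ring B), which places H-9 cis to the C10 methyl and the side chain trans to it; C4 forms as a mixture that is of no consequence because it is re-made in step 16.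

Step 15
Reactants: 29 saturated keto ester
Product: 30 methyl 5-[(3S)-5-[tert-butyl(dimethyl)silyl]oxy-3-methylpentyl]-4a-methyl-6-methylidenedecahydronaphthalene-1-carboxylate (ring stereocentres as in 29)
Conditions: Zn, CH2Br2, TiCl4, THF (reagent pre-formed at 0–5 °C); then 29, CH2Cl2, 0 °C → rt
Reagents that add atoms: dibromomethane BrCBr
Why: Lombardo–Takai methylenation: the gem-dizinc reagent activated by TiCl4 adds to the ketone and eliminates to the alkene without a basic ylide, so the ester is spared and the epimerisable C9 centre set in step 14 keeps its configuration and is locked once C8 no longer carries a carbonyl.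

Step 16
Reactants: 30 methylidene ester
Product: 32 methyl 1,4a-dimethyl-6-methylidene-5-[(3S)-5-[tert-butyl(dimethyl)silyl]oxy-3-methylpentyl]decahydronaphthalene-1-carboxylate (ester on C4 cis to the C10 methyl), via lithium ester enolate 31 (not isolated)
Conditions: LiN(iPr)2 (1.5 equiv), THF, −78 → 0 °C; MeI, HMPA, −78 °C → rt
Reagents that add atoms: lithium diisopropylamide [Li+].CC(C)[N-]C(C)C (lithium of 31 only); iodomethane CI
Why: Alkylation of the ester enolate: A(1,3) strain in the exocyclic enolate keeps C6 axial on ring A, so the C10 methyl is 1,3-diaxial to one face of C4 and MeI enters from the other, equatorial side, which should place the new methyl trans and the ester cis to the C10 methyl and erases the C4 mixture from step 14.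

Step 17
Reactants: 32 quaternary methyl ester
Product: 33 the corresponding C19 carboxylic acid (C15 silyl ether retained)
Conditions: NaSEt (5 equiv), DMF, 100 °C; then aq HCl to pH 3
Reagents that add atoms: none
Why: SN2 dealkylation of a hindered methyl ester: the thiolate attacks the O-methyl carbon (alkyl–oxygen cleavage) and so avoids the shielded carbonyl on the quaternary carbon; the alkene is inert and any loss of the silyl ether is harmless because it is removed in the next step.

Step 18
Reactants: 33 silyloxy acid
Product: 34 hydroxy acid (C15 OH, C19 CO2H)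
Conditions: Bu4NF, THF, rt; aq NH4Cl/dil. HCl
Reagents that add atoms: none
Why: Fluoride-induced cleavage of the silyl ether, driven by the strong Si–F bond, frees the C15 hydroxyl; the carboxylate and the exocyclic alkene are unaffected.

Step 19
Reactants: 34 hydroxy acid; 35 Meldrum's acid (2,2-dimethyl-1,3-dioxane-4,6-dione)
Product: 36 C15 malonic acid half ester of 34
Conditions: 35 (1.3 equiv), toluene, 100 °C
Reagents that add atoms: none
Why: Acylation of the primary alcohol by Meldrum's acid (thermal ring opening with loss of acetone) gives the malonic acid half ester; the tertiary C19 acid is too hindered to compete.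

Step 20
Reactants: 36 malonic acid half ester; 37 3,4-dihydroxybenzaldehyde
Product: 39 CNP0130717.2, via arylidene malonate 38 (not isolated)
Conditions: 37 (1.5 equiv), pyridine, piperidine (cat.), 50 °C; dil. HCl work-up under argon
Reagents that add atoms: none
Why: Knoevenagel–Doebner condensation: the malonate half ester condenses with the aldehyde under amine catalysis and 38 loses CO2 to give the (E)-cinnamate, the thermodynamically favoured geometry, with the catechol and the C19 acid left unprotected.

**Compound list**
1 | methyl 4-hydroxy-3-methylbenzoate | COC(=O)c1ccc(O)c(C)c1 | starting material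
2 | methyl 3-bromo-4-hydroxy-5-methylbenzoate | COC(=O)c1cc(C)c(O)c(Br)c1 | intermediate
3 | methyl 3-bromo-4-methoxy-5-methylbenzoate | COC(=O)c1cc(C)c(OC)c(Br)c1 | intermediate
4 | methyl 4-methoxy-3-methyl-5-(4,4,5,5-tetramethyl-1,3,2-dioxaborolan-2-yl)benzoate | COC(=O)c1cc(C)c(OC)c(B2OC(C)(C)C(C)(C)O2)c1 | intermediate
5 | methyl 3-hydroxy-4-methoxy-5-methylbenzoate | COC(=O)c1cc(C)c(OC)c(O)c1 | intermediate
6 | tert-butyl acrylate | C=CC(=O)OC(C)(C)C | starting material
7 | methyl 4,4-dimethoxy-5-methyl-3-oxocyclohexa-1,5-diene-1-carboxylate (masked o-benzoquinone) | COC(=O)C1=CC(=O)C(OC)(OC)C(C)=C1 | intermediate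
8 | rac-7-tert-butyl 2-methyl 5,5-dimethoxy-4-methyl-6-oxobicyclo[2.2.2]oct-2-ene-2,7-dicarboxylate, 7-ester syn to C2=C3 | O=C1C(OC)(OC)[C@@]2(C)C[C@H](C(=O)OC(C)(C)C)[C@@H]1C(C(=O)OC)=C2 | intermediate
9 | rac-7-tert-butyl 2-methyl 4-methyl-6-oxobicyclo[2.2.2]oct-2-ene-2,7-dicarboxylate, 7-ester syn to C2=C3 | O=C1C[C@@]2(C)C[C@H](C(=O)OC(C)(C)C)[C@@H]1C(C(=O)OC)=C2 | intermediate
10 | rac-2-(methoxycarbonyl)-4-methyl-6-oxobicyclo[2.2.2]oct-2-ene-7-carboxylic acid (locants as in 9) | O=C1C[C@@]2(C)C[C@H](C(=O)O)[C@@H]1C(C(=O)OC)=C2 | intermediate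
11 | 1-phenylethylammonium salt of the (1R,4R)-enantiomer of 10 (the structures here and in step 7 do not show the hand of the amine) | O=C1C[C@@]2(C)C[C@H](C(=O)[O-])[C@@H]1C(C(=O)OC)=C2.CC([NH3+])c1ccccc1 | intermediate
12 | (1R,4R)-enantiomer of acid 10, free acid | O=C1C[C@@]2(C)C[C@H](C(=O)O)[C@@H]1C(C(=O)OC)=C2 | intermediate
13 | acid chloride of 12 | O=C1C[C@@]2(C)C[C@H](C(Cl)=O)[C@@H]1C(C(=O)OC)=C2 | intermediate
14 | O-acyl thiohydroxamate of 12 (2-thioxopyridin-1(2H)-yl ester) | O=C1C[C@@]2(C)C[C@H](C(=O)ON3C=CC=CC3=S)[C@@H]1C(C(=O)OC)=C2 | intermediate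
15 | methyl (1R,4R)-4-methyl-6-oxobicyclo[2.2.2]oct-2-ene-2-carboxylate | O=C1C[C@@]2(C)CC[C@@H]1C(C(=O)OC)=C2 | intermediate
16 | methyl (R)-3-methylglutarate (methyl hydrogen (3R)-3-methylpentanedioate) | COC(=O)C[C@H](C)CC(=O)O | starting material
17 | methyl (3R)-5-hydroxy-3-methylpentanoate | COC(=O)C[C@H](C)CCO | intermediate
18 | methyl (3R)-5-[tert-butyl(dimethyl)silyl]oxy-3-methylpentanoate | COC(=O)C[C@H](C)CCO[Si](C)(C)C(C)(C)C | intermediate
19 | (3R)-5-[tert-butyl(dimethyl)silyl]oxy-3-methylpentanal | O=CC[C@H](C)CCO[Si](C)(C)C(C)(C)C | intermediate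
20 | lithium enolate of 15 (C8–O, C8=C9) | [O-]C1=C[C@@]2(C)CC[C@@H]1C(C(=O)OC)=C2.[Li+] | intermediate
21 | aldol adduct of 15 and 19 (C9–C11 bond, C11 hydroxyl; mixture at C9 and C11) | O=C1C(C(O)C[C@H](C)CCO[Si](C)(C)C(C)(C)C)[C@@]2(C)CC[C@@H]1C(C(=O)OC)=C2 | intermediate
22 | C11 methanesulfonate of 21 | O=C1C(C(OS(C)(=O)=O)C[C@H](C)CCO[Si](C)(C)C(C)(C)C)[C@@]2(C)CC[C@@H]1C(C(=O)OC)=C2 | intermediate
23 | methyl (1R,4S,5Z)-5-[(3S)-5-[tert-butyl(dimethyl)silyl]oxy-3-methylpentylidene]-4-methyl-6-oxobicyclo[2.2.2]oct-2-ene-2-carboxylate | O=C1/C(=C\C[C@H](C)CCO[Si](C)(C)C(C)(C)C)[C@@]2(C)CC[C@@H]1C(C(=O)OC)=C2 | intermediate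
24 | vinylmagnesium bromide | C=C[Mg]Br | starting material
25 | methyl (1R,4S,5Z,6R)-6-ethenyl-6-hydroxy-4-methyl-5-[(3S)-5-[tert-butyl(dimethyl)silyl]oxy-3-methylpentylidene]bicyclo[2.2.2]oct-2-ene-2-carboxylate (vinyl syn to C2=C3, hydroxyl syn to the ethano bridge) | C=C[C@]1(O)/C(=C\C[C@H](C)CCO[Si](C)(C)C(C)(C)C)[C@@]2(C)CC[C@@H]1C(C(=O)OC)=C2 | intermediate
26 | potassium alkoxide of 25 | C=C[C@]1([O-])/C(=C\C[C@H](C)CCO[Si](C)(C)C(C)(C)C)[C@@]2(C)CC[C@@H]1C(C(=O)OC)=C2.[K+] | intermediate
27 | potassium enolate of 28 (C8–O, C7=C8) | [O-]C1=CC[C@H]2[C@](C)(CCC=C2C(=O)OC)/C1=C/C[C@H](C)CCO[Si](C)(C)C(C)(C)C.[K+] | intermediate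
28 | methyl (4aS,8aS,5Z)-5-[(3S)-5-[tert-butyl(dimethyl)silyl]oxy-3-methylpentylidene]-4a-methyl-6-oxo-3,4,4a,5,6,7,8,8a-octahydronaphthalene-1-carboxylate (cis-fused; H-8a and 4a-methyl syn) | O=C1CC[C@H]2[C@](C)(CCC=C2C(=O)OC)/C1=C/C[C@H](C)CCO[Si](C)(C)C(C)(C)C | intermediate
29 | methyl 5-[(3S)-5-[tert-butyl(dimethyl)silyl]oxy-3-methylpentyl]-4a-methyl-6-oxodecahydronaphthalene-1-carboxylate (cis-fused; 4a-methyl, H-8a and H-5 syn, side chain anti; C1 of the naphthalene = labdane C4 as a mixture) | O=C1CC[C@H]2[C@](C)(CCCC2C(=O)OC)[C@@H]1CC[C@H](C)CCO[Si](C)(C)C(C)(C)C | intermediate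
30 | methyl 5-[(3S)-5-[tert-butyl(dimethyl)silyl]oxy-3-methylpentyl]-4a-methyl-6-methylidenedecahydronaphthalene-1-carboxylate (ring stereocentres as in 29) | C=C1CC[C@H]2[C@](C)(CCCC2C(=O)OC)[C@@H]1CC[C@H](C)CCO[Si](C)(C)C(C)(C)C | intermediate
31 | lithium ester enolate of 30 (C4=C19) | C=C1CC[C@H]2[C@](C)(CCCC2=C([O-])OC)[C@@H]1CC[C@H](C)CCO[Si](C)(C)C(C)(C)C.[Li+] | intermediate
32 | methyl 1,4a-dimethyl-6-methylidene-5-[(3S)-5-[tert-butyl(dimethyl)silyl]oxy-3-methylpentyl]decahydronaphthalene-1-carboxylate (ester, 4a-methyl, H-8a and H-5 syn; 1-methyl and side chain anti) | C=C1CC[C@H]2[C@](C)(CCC[C@]2(C)C(=O)OC)[C@@H]1CC[C@H](C)CCO[Si](C)(C)C(C)(C)C | intermediate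
33 | carboxylic acid from 32 (C19 CO2H, C15 silyl ether) | C=C1CC[C@H]2[C@](C)(CCC[C@]2(C)C(=O)O)[C@@H]1CC[C@H](C)CCO[Si](C)(C)C(C)(C)C | intermediate
34 | hydroxy acid (C19 CO2H, C15 OH) | C=C1CC[C@H]2[C@](C)(CCC[C@]2(C)C(=O)O)[C@@H]1CC[C@H](C)CCO | intermediate
35 | Meldrum's acid (2,2-dimethyl-1,3-dioxane-4,6-dione) | CC1(C)OC(=O)CC(=O)O1 | starting material
36 | C15 malonic acid half ester of 34 | C=C1CC[C@H]2[C@](C)(CCC[C@]2(C)C(=O)O)[C@@H]1CC[C@H](C)CCOC(=O)CC(=O)O | intermediate
37 | 3,4-dihydroxybenzaldehyde | O=Cc1ccc(O)c(O)c1 | starting material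
38 | (3,4-dihydroxybenzylidene)malonic acid half ester of 34 | C=C1CC[C@H]2[C@](C)(CCC[C@]2(C)C(=O)O)[C@@H]1CC[C@H](C)CCOC(=O)C(=Cc1ccc(O)c(O)c1)C(=O)O | intermediate
39 | CNP0130717.2: (1S,4aR,5R,8aS)-5-[(3S)-5-[(2E)-3-(3,4-dihydroxyphenyl)prop-2-enoyl]oxy-3-methylpentyl]-1,4a-dimethyl-6-methylidenedecahydronaphthalene-1-carboxylic acid (labdane numbering 4S,5S,9R,10R,13S) | C=C1CC[C@H]2[C@](C)(CCC[C@]2(C)C(=O)O)[C@@H]1CC[C@H](C)CCOC(=O)/C=C/c1ccc(O)c(O)c1 | target

**Step count**
Total: 20 steps. Longest linear sequence: 18 steps (steps 1–8 and 11–20); the side-chain branch is steps 9–10.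

**Steps most likely to fail, with fallbacks**

Step 13 (key step). The potassium enolate 27 carries the C4 ester within reach of C7, so an intramolecular acylation that closes a bridged diketone, or plain fragmentation of alkoxide 26, may compete with the [3,3] shift. The fallback takes the ester out of play as a carboxylate. It sets out from 25, whose methyl ester is hydrolysed with LiOH in THF/MeOH/H2O to the carbinol acid F1. F1 is treated with KH (3 equiv) and 18-crown-6 in THF and rearranges as its dianion, whose carboxylate cannot be acylated, to give the keto acid F2 after acidification. Esterification of F2 with Me3SiCHN2 in toluene/MeOH comes back to the route at 28.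

Step 14. Delivery of hydrogen to C9 may not be selective for the convex face if the conformer with the C10 methyl axial on ring B is populated, and the C9 centre would then be formed as a mixture that base cannot be trusted to correct. The fallback sets C9 before the rearrangement, in the rigid bicycle. It sets out from 23: conjugate reduction with [(Ph3P)CuH]6 in toluene (hydride to C11) and protonation of the copper enolate at C9 from the etheno-bridge face should give the saturated ketone F3, with the side chain syn to the C1–C2 bridge. Addition of vinylmagnesium bromide with CeCl3 as in step 12, where the C9 substituent now also shields the ethano-bridge face, gives the carbinol F4. Rearrangement with KH and 18-crown-6 as in step 13 gives the cis-fused ketone F5 with C9 already in place, and hydrogenation of its C3=C4 enoate over Pd on carbon comes back to the route at 29.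

Step 7. The two diastereomeric salts may not differ enough in solubility, so that crystallisation enriches slowly or not at all. The fallback moves the resolution to the ketone. It sets out from racemic 10, which is decarboxylated as in step 8 (through the racemic forms of 13 and 14) to the racemic ketone F6. Addition of the lithium salt of (S)-N,S-dimethyl-S-phenylsulfoximine (sulfoximine, n-BuLi, THF, −78 °C) to the C8 carbonyl from the etheno-bridge face gives two diastereomeric β-hydroxy sulfoximines, which are separated by chromatography: the adduct of the required enantiomer F7 and the adduct of the other enantiomer F8, which is discarded. Heating F7 in toluene at 110 °C reverses the addition, releases the sulfoximine and comes back to the route at 15.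

**Further compounds**
F1 | step 13 | carbinol acid: carboxylic acid corresponding to 25 | C=C[C@]1(O)/C(=C\C[C@H](C)CCO[Si](C)(C)C(C)(C)C)[C@@]2(C)CC[C@@H]1C(C(=O)O)=C2
F2 | step 13 | keto acid: carboxylic acid corresponding to 28 | O=C1CC[C@H]2[C@](C)(CCC=C2C(=O)O)/C1=C/C[C@H](C)CCO[Si](C)(C)C(C)(C)C
F3 | step 14 | saturated bicyclic ketone: 23 with C9–C11 reduced, side chain syn to the ethano bridge | O=C1[C@@H](CC[C@H](C)CCO[Si](C)(C)C(C)(C)C)[C@@]2(C)CC[C@@H]1C(C(=O)OC)=C2
F4 | step 14 | vinyl carbinol from F3 (vinyl syn to the etheno bridge) | C=C[C@]1(O)[C@@H](CC[C@H](C)CCO[Si](C)(C)C(C)(C)C)[C@@]2(C)CC[C@@H]1C(C(=O)OC)=C2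
F5 | step 14 | cis-fused keto enoate with C9 saturated (28 with C9–C11 reduced, side chain anti to the C10 methyl) | O=C1CC[C@H]2[C@](C)(CCC=C2C(=O)OC)[C@@H]1CC[C@H](C)CCO[Si](C)(C)C(C)(C)C
F6 | step 7 | racemic methyl 4-methyl-6-oxobicyclo[2.2.2]oct-2-ene-2-carboxylate (shown as the enantiomer 15) | O=C1C[C@@]2(C)CC[C@@H]1C(C(=O)OC)=C2
F7 | step 7 | β-hydroxy sulfoximine from the (1R,4R)-ketone and the (S)-sulfoximine | CN=[S@@](=O)(c1ccccc1)C[C@]1(O)C[C@@]2(C)CC[C@@H]1C(C(=O)OC)=C2
F8 | step 7 | β-hydroxy sulfoximine from the (1S,4S)-ketone and the (S)-sulfoximine (discarded diastereomer) | CN=[S@@](=O)(c1ccccc1)C[C@@]1(O)C[C@]2(C)CC[C@H]1C(C(=O)OC)=C2
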